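**Retrosynthetic overview**

- Target 25 is the chain A–O–[B–C]–O–[D–E]–O–[F–G]–O–H; the last step cleaves all twenty methyl ethers of 24.
- The strategy rests on ring B (and the identical rings D and F): oxygen on C1, C2, C4, C5 and C6 and a single CH at C3. This maps onto the four carbons of dimethyl squarate (C1, C6, C5, C4) plus a 1-aryloxyvinyl unit (C2, C3) that already carries the hindered oxygen to ring C (E, G).
- Thermal electrocyclic ring expansion of cyclobutenone 8 forms the C3–C4 bond and closes this ring. It leads to one building block, bromide 15 (pentaoxygenated ring with MOM on its C1 oxygen, joined to a 2,6-dimethoxyaryl ring with Br at C4), which is used three times.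
- The four remaining ethers (G–H, E–F, C–D, A–B) each join a di-ortho-substituted phenol oxygen to an unhindered aryl bromide under copper catalysis. The chain grows from ring H toward ring A by coupling 15 and removing MOM, and ends with 1-bromo-3,5-dimethoxybenzene.
- Ring order: rings C/E/G come preformed from quinone 1, rings B/D/F are closed in step 6, rings H and A are bought.

Key step: step 6

Assumption: the target is achiral, so no stereocontrol is needed; 7 and 8 are racemic and their only stereocentre is destroyed in step 6.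

**Route**

Step 1
Reactants: 1 2,6-dimethoxy-1,4-benzoquinone
Product: 2 2,6-dimethoxybenzene-1,4-diol
Conditions: Na2S2O4, H2O/EtOAc, rt, under N2
Reagents that add atoms: none
Why: Dithionite reduction of a p-quinone to its hydroquinone is a clean two-electron reduction and nothing else in 1 is reducible.

Step 2
Reactants: 2 2,6-dimethoxybenzene-1,4-diol
Product: 3 2,6-dimethoxy-4-[(triisopropylsilyl)oxy]phenol
Conditions: TIPSCl (1.05 equiv), imidazole, DMF, 0 °C to rt
Reagents that add atoms: chlorotri(propan-2-yl)silane, CC(C)[Si](Cl)(C(C)C)C(C)C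
Why: Sterically controlled silyl ether formation: the C4 hydroxyl between two CH groups (also the more acidic one) should react much faster with the bulky chlorosilane than the C1 hydroxyl between two methoxy groups, and a silyl ether is used because it has no benzylic C–H that t-BuLi could metalate in step 4.

Step 3
Reactants: 3 2,6-dimethoxy-4-[(triisopropylsilyl)oxy]phenol
Product: 4 [4-(ethenyloxy)-3,5-dimethoxyphenoxy]tri(propan-2-yl)silane
Conditions: 2,4,6-trivinylcyclotriboroxane–pyridine complex, Cu(OAc)2 (1 equiv), pyridine, CH2Cl2, rt, air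
Reagents that add atoms: 2,4,6-trivinylcyclotriboroxane–pyridine complex, C=CB1OB(C=C)OB(C=C)O1.c1ccncc1
Why: Copper-promoted oxidative O-vinylation of a phenol with a vinylboron reagent (Chan–Lam type coupling) runs at room temperature under nearly neutral conditions, tolerates ortho substituents and leaves the silyl ether untouched.

Step 4
Reactants: 4 [4-(ethenyloxy)-3,5-dimethoxyphenoxy]tri(propan-2-yl)silane; 5 dimethyl squarate (3,4-dimethoxycyclobut-3-ene-1,2-dione)
Product: 7 racemic 4-(1-{2,6-dimethoxy-4-[(triisopropylsilyl)oxy]phenoxy}ethenyl)-4-hydroxy-2,3-dimethoxycyclobut-2-en-1-one, via vinyllithium 6 (not isolated)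
Conditions: t-BuLi (1.1 equiv), THF, −78 °C; then 5 (1.2 equiv), −78 °C; aq. NH4Cl at −78 °C
Reagents that add atoms: none
Why: Alpha-lithiation of an enol ether followed by 1,2-addition to a squarate carbonyl: the vinylic C–H next to oxygen is the most acidic site (both ortho positions are blocked and the bulky silyl ether shields the remaining ring C–H), and the carbinol centre forms racemic without consequence because step 6 destroys it.

Step 5
Reactants: 7 racemic 4-(1-{2,6-dimethoxy-4-[(triisopropylsilyl)oxy]phenoxy}ethenyl)-4-hydroxy-2,3-dimethoxycyclobut-2-en-1-one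
Product: 8 racemic 4-(1-{2,6-dimethoxy-4-[(triisopropylsilyl)oxy]phenoxy}ethenyl)-2,3-dimethoxy-4-(methoxymethoxy)cyclobut-2-en-1-one
Conditions: MOMCl, iPr2NEt, CH2Cl2, 0 °C to rt
Reagents that add atoms: chloromethyl methyl ether, COCCl
Why: MOM ether formation on the tertiary carbinol with an amine base masks the oxygen that becomes the hindered C1 oxygen of ring B, so the two oxygens of the later hydroquinone are differentiated before the ring is made.

Step 6
Reactants: 8 racemic 4-(1-{2,6-dimethoxy-4-[(triisopropylsilyl)oxy]phenoxy}ethenyl)-2,3-dimethoxy-4-(methoxymethoxy)cyclobut-2-en-1-one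
Product: 11 5-{2,6-dimethoxy-4-[(triisopropylsilyl)oxy]phenoxy}-2,3-dimethoxy-4-(methoxymethoxy)phenol, via dienylketene 9 (not isolated), via cyclohexadienone 10 (not isolated)
Conditions: degassed toluene (dilute), 110 °C, Ar
Reagents that add atoms: none
Why: Heating opens the cyclobutenone by conrotatory 4π electrocyclic ring opening in which the donor OMOM group on the carbinol carbon rotates outward, so the aryloxyvinyl group ends cis to the ketene in dienylketene 9. Thermal 6π electrocyclisation of 9 then joins the ketene carbon (future C4 of ring B) to the vinyl CH2 (future C3) and closes ring B as a six-membered carbocycle, cyclohexa-2,4-dienone 10, which tautomerises irreversibly to phenol 11. The closest known reaction type is the Moore ring expansion of squarate-derived 4-alkenyl-4-alkoxycyclobutenones, 1-alkoxyvinyl cases included, to monoprotected polyoxygenated hydroquinones. No stereocentre is formed and the racemic carbinol centre of 8 disappears on aromatisation. Regiochemistry is fixed by connectivity: the squarate carbons become C1, C6, C5 and C4, the aryloxy-bearing vinyl carbon becomes C2 and its CH2 becomes the only CH, C3. The step also has to distinguish the two hydroquinone oxygens, and the MOM group secures this by staying on the hindered C1 oxygen while the ketene oxygen appears as the free C4 hydroxyl.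

Step 7
Reactants: 11 5-{2,6-dimethoxy-4-[(triisopropylsilyl)oxy]phenoxy}-2,3-dimethoxy-4-(methoxymethoxy)phenol
Product: 12 {3,5-dimethoxy-4-[3,4,5-trimethoxy-2-(methoxymethoxy)phenoxy]phenoxy}tri(propan-2-yl)silane
Conditions: MeI, K2CO3, acetone, 40 °C
Reagents that add atoms: iodomethane, CI
Why: Williamson methylation of the only free phenol, which sits between a CH and a methoxy group, should be fast under carbonate conditions that leave the aryl silyl ether and the MOM acetal intact.

Step 8
Reactants: 12 {3,5-dimethoxy-4-[3,4,5-trimethoxy-2-(methoxymethoxy)phenoxy]phenoxy}tri(propan-2-yl)silane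
Product: 14 3,5-dimethoxy-4-[3,4,5-trimethoxy-2-(methoxymethoxy)phenoxy]phenyl trifluoromethanesulfonate, via ammonium phenoxide 13 (not isolated)
Conditions: TBAF (1.1 equiv), THF, 0 °C; then PhNTf2, 0 °C to rt
Reagents that add atoms: N-phenylbis(trifluoromethanesulfonimide), O=S(=O)(N(c1ccccc1)S(=O)(=O)C(F)(F)F)C(F)(F)F
Why: Fluoride desilylation gives the tetrabutylammonium phenoxide, which is sulfonylated in the same flask by the triflimide (aryl triflate formation) while MOM and methyl ethers are inert.

Step 9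
Reactants: 14 3,5-dimethoxy-4-[3,4,5-trimethoxy-2-(methoxymethoxy)phenoxy]phenyl trifluoromethanesulfonate
Product: 15 1-(4-bromo-2,6-dimethoxyphenoxy)-3,4,5-trimethoxy-2-(methoxymethoxy)benzene
Conditions: LiBr, [Cp*Ru(MeCN)3]OTf (5 mol%), 1,3-dimethyl-2-imidazolidinone, 100 °C
Reagents that add atoms: lithium bromide, [Li+].[Br-]
Why: Ruthenium-catalysed conversion of an aryl triflate into an aryl bromide (bromide substitution on the η6-bound arene) turns the unhindered C4 position of the dimethoxyaryl ring into the electrophile needed for copper catalysis without exposing the electron-rich pentaoxygenated ring to an electrophilic brominating agent.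

Step 10
Reactants: 15 1-(4-bromo-2,6-dimethoxyphenoxy)-3,4,5-trimethoxy-2-(methoxymethoxy)benzene; 16 2,4,6-trimethoxyphenol
Product: 17 1-[2,6-dimethoxy-4-(2,4,6-trimethoxyphenoxy)phenoxy]-3,4,5-trimethoxy-2-(methoxymethoxy)benzene
Conditions: CuI (10 mol%), picolinic acid (20 mol%), K3PO4, DMSO, 90 °C, Ar
Reagents that add atoms: none
Why: Ullmann diaryl ether coupling with CuI and picolinic acid is suited to di-ortho-substituted phenols and joins the ring H phenoxide to the unhindered C–Br carbon of ring G, with the MOM acetal stable to phosphate base.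

Step 11
Reactants: 17 1-[2,6-dimethoxy-4-(2,4,6-trimethoxyphenoxy)phenoxy]-3,4,5-trimethoxy-2-(methoxymethoxy)benzene
Product: 18 6-[2,6-dimethoxy-4-(2,4,6-trimethoxyphenoxy)phenoxy]-2,3,4-trimethoxyphenol
Conditions: HCl (cat.), MeOH/THF, 50 °C, Ar
Reagents that add atoms: none
Why: Acid-catalysed acetal exchange with methanol removes the MOM group and frees the C1 hydroxyl of ring F, while aryl methyl ethers and diaryl ethers are stable to dilute acid.

Step 12
Reactants: 18 6-[2,6-dimethoxy-4-(2,4,6-trimethoxyphenoxy)phenoxy]-2,3,4-trimethoxyphenol; 15 1-(4-bromo-2,6-dimethoxyphenoxy)-3,4,5-trimethoxy-2-(methoxymethoxy)benzene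
Product: 19 MOM-protected pentaaryl ether of rings D to H (18 arylated on its phenol oxygen by the aryl group of 15; MOM on the C1 oxygen of ring D)
Conditions: CuI (10 mol%), picolinic acid (20 mol%), K3PO4, DMSO, 90–100 °C, Ar
Reagents that add atoms: none
Why: The same Ullmann diaryl ether coupling joins the hindered C1 phenoxide of ring F to the unhindered C4 carbon of ring E, and self-coupling of 15 is impossible because its own phenol is masked as the MOM ether.

Step 13
Reactants: 19 MOM-protected pentaaryl ether of rings D to H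
Product: 20 pentaaryl ether of rings D to H with free C1 hydroxyl on ring D
Conditions: HCl (cat.), MeOH/THF, 50 °C, Ar
Reagents that add atoms: none
Why: Acid-catalysed MOM acetal cleavage as in step 11, with all other ethers inert.

Step 14
Reactants: 20 pentaaryl ether of rings D to H with free C1 hydroxyl on ring D; 15 1-(4-bromo-2,6-dimethoxyphenoxy)-3,4,5-trimethoxy-2-(methoxymethoxy)benzene
Product: 21 MOM-protected heptaaryl ether of rings B to H (MOM on the C1 oxygen of ring B)
Conditions: CuI (20 mol%), picolinic acid (40 mol%), K3PO4, DMSO, 100 °C, Ar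
Reagents that add atoms: none
Why: Ullmann diaryl ether coupling of the C1 phenoxide of ring D with the C4 bromide of ring C, the third use of the same bond-forming pattern between a hindered oxygen and an unhindered aryl carbon.

Step 15
Reactants: 21 MOM-protected heptaaryl ether of rings B to H
Product: 22 heptaaryl ether of rings B to H with free C1 hydroxyl on ring B
Conditions: HCl (cat.), MeOH/THF, 50 °C, Ar
Reagents that add atoms: none
Why: Acid-catalysed MOM acetal cleavage frees the C1 hydroxyl of ring B for the last arylation.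

Step 16
Reactants: 22 heptaaryl ether of rings B to H with free C1 hydroxyl on ring B; 23 1-bromo-3,5-dimethoxybenzene
Product: 24 icosa-O-methyl ether of the target (rings A to H)
Conditions: CuI (20 mol%), picolinic acid (40 mol%), K3PO4, DMSO, 100 °C, Ar
Reagents that add atoms: none
Why: Ullmann diaryl ether coupling of the hindered ring B phenoxide with a simple unhindered aryl bromide installs ring A and completes the carbon–oxygen skeleton.

Step 17
Reactants: 24 icosa-O-methyl ether of the target
Product: 25 CNP0319661.0 (icosahydroxy octaaryl heptaether, rings A to H)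
Conditions: BBr3 (large excess), CH2Cl2, −78 °C to rt; then H2O, 0 °C, Ar
Reagents that add atoms: none
Why: Lewis acid-mediated ether cleavage with BBr3 removes all twenty methyl groups by bromide attack at methyl carbon, whereas the seven diaryl ether links offer no alkyl carbon to attack and should survive, and hydrolysis of the aryl borates gives the free polyphenol.

**Compound list**

1 | 2,6-dimethoxy-1,4-benzoquinone | COC1=CC(=O)C=C(OC)C1=O | starting material
2 | 2,6-dimethoxybenzene-1,4-diol | COc1cc(O)cc(OC)c1O | intermediate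
3 | 2,6-dimethoxy-4-[(triisopropylsilyl)oxy]phenol | COc1cc(O[Si](C(C)C)(C(C)C)C(C)C)cc(OC)c1O | intermediate
4 | [4-(ethenyloxy)-3,5-dimethoxyphenoxy]tri(propan-2-yl)silane | C=COc1c(OC)cc(O[Si](C(C)C)(C(C)C)C(C)C)cc1OC | intermediate
5 | dimethyl squarate | COC1=C(OC)C(=O)C1=O | starting material
6 | 1-{2,6-dimethoxy-4-[(triisopropylsilyl)oxy]phenoxy}ethenyllithium (not isolated) | [Li]C(=C)Oc1c(OC)cc(O[Si](C(C)C)(C(C)C)C(C)C)cc1OC | intermediate
7 | racemic 4-(1-{2,6-dimethoxy-4-[(triisopropylsilyl)oxy]phenoxy}ethenyl)-4-hydroxy-2,3-dimethoxycyclobut-2-en-1-one | COC1=C(OC)C(O)(C(=C)Oc2c(OC)cc(O[Si](C(C)C)(C(C)C)C(C)C)cc2OC)C1=O | intermediate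
8 | racemic 4-(1-{2,6-dimethoxy-4-[(triisopropylsilyl)oxy]phenoxy}ethenyl)-2,3-dimethoxy-4-(methoxymethoxy)cyclobut-2-en-1-one | COCOC1(C(=C)Oc2c(OC)cc(O[Si](C(C)C)(C(C)C)C(C)C)cc2OC)C(OC)=C(OC)C1=O | intermediate
9 | (3Z)-5-{2,6-dimethoxy-4-[(triisopropylsilyl)oxy]phenoxy}-2,3-dimethoxy-4-(methoxymethoxy)hexa-1,3,5-trien-1-one (not isolated) | O=C=C(OC)/C(OC)=C(\C(=C)Oc1c(OC)cc(O[Si](C(C)C)(C(C)C)C(C)C)cc1OC)OCOC | intermediate
10 | 5-{2,6-dimethoxy-4-[(triisopropylsilyl)oxy]phenoxy}-2,3-dimethoxy-4-(methoxymethoxy)cyclohexa-2,4-dien-1-one (not isolated) | O=C1CC(Oc2c(OC)cc(O[Si](C(C)C)(C(C)C)C(C)C)cc2OC)=C(OCOC)C(OC)=C1OC | intermediate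
11 | 5-{2,6-dimethoxy-4-[(triisopropylsilyl)oxy]phenoxy}-2,3-dimethoxy-4-(methoxymethoxy)phenol | COCOc1c(Oc2c(OC)cc(O[Si](C(C)C)(C(C)C)C(C)C)cc2OC)cc(O)c(OC)c1OC | intermediate
12 | {3,5-dimethoxy-4-[3,4,5-trimethoxy-2-(methoxymethoxy)phenoxy]phenoxy}tri(propan-2-yl)silane | COCOc1c(Oc2c(OC)cc(O[Si](C(C)C)(C(C)C)C(C)C)cc2OC)cc(OC)c(OC)c1OC | intermediate
13 | tetrabutylammonium 3,5-dimethoxy-4-[3,4,5-trimethoxy-2-(methoxymethoxy)phenoxy]phenolate (not isolated) | COCOc1c(Oc2c(OC)cc([O-])cc2OC)cc(OC)c(OC)c1OC.CCCC[N+](CCCC)(CCCC)CCCC | intermediate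
14 | 3,5-dimethoxy-4-[3,4,5-trimethoxy-2-(methoxymethoxy)phenoxy]phenyl trifluoromethanesulfonate | COCOc1c(Oc2c(OC)cc(OS(=O)(=O)C(F)(F)F)cc2OC)cc(OC)c(OC)c1OC | intermediate
15 | 1-(4-bromo-2,6-dimethoxyphenoxy)-3,4,5-trimethoxy-2-(methoxymethoxy)benzene | COCOc1c(Oc2c(OC)cc(Br)cc2OC)cc(OC)c(OC)c1OC | intermediate
16 | 2,4,6-trimethoxyphenol | COc1cc(OC)c(O)c(OC)c1 | starting material
17 | 1-[2,6-dimethoxy-4-(2,4,6-trimethoxyphenoxy)phenoxy]-3,4,5-trimethoxy-2-(methoxymethoxy)benzene | COCOc1c(Oc2c(OC)cc(Oc3c(OC)cc(OC)cc3OC)cc2OC)cc(OC)c(OC)c1OC | intermediate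
18 | 6-[2,6-dimethoxy-4-(2,4,6-trimethoxyphenoxy)phenoxy]-2,3,4-trimethoxyphenol | Oc1c(Oc2c(OC)cc(Oc3c(OC)cc(OC)cc3OC)cc2OC)cc(OC)c(OC)c1OC | intermediate
19 | MOM-protected pentaaryl ether of rings D to H | COCOc1c(Oc2c(OC)cc(Oc3c(Oc4c(OC)cc(Oc5c(OC)cc(OC)cc5OC)cc4OC)cc(OC)c(OC)c3OC)cc2OC)cc(OC)c(OC)c1OC | intermediate
20 | pentaaryl ether of rings D to H, free C1 hydroxyl on ring D | Oc1c(Oc2c(OC)cc(Oc3c(Oc4c(OC)cc(Oc5c(OC)cc(OC)cc5OC)cc4OC)cc(OC)c(OC)c3OC)cc2OC)cc(OC)c(OC)c1OC | intermediate
21 | MOM-protected heptaaryl ether of rings B to H | COCOc1c(Oc2c(OC)cc(Oc3c(Oc4c(OC)cc(Oc5c(Oc6c(OC)cc(Oc7c(OC)cc(OC)cc7OC)cc6OC)cc(OC)c(OC)c5OC)cc4OC)cc(OC)c(OC)c3OC)cc2OC)cc(OC)c(OC)c1OC | intermediate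
22 | heptaaryl ether of rings B to H, free C1 hydroxyl on ring B | Oc1c(Oc2c(OC)cc(Oc3c(Oc4c(OC)cc(Oc5c(Oc6c(OC)cc(Oc7c(OC)cc(OC)cc7OC)cc6OC)cc(OC)c(OC)c5OC)cc4OC)cc(OC)c(OC)c3OC)cc2OC)cc(OC)c(OC)c1OC | intermediate
23 | 1-bromo-3,5-dimethoxybenzene | COc1cc(Br)cc(OC)c1 | starting material
24 | icosa-O-methyl ether of the target | COc1cc(OC)cc(Oc2c(Oc3c(OC)cc(Oc4c(Oc5c(OC)cc(Oc6c(Oc7c(OC)cc(Oc8c(OC)cc(OC)cc8OC)cc7OC)cc(OC)c(OC)c6OC)cc5OC)cc(OC)c(OC)c4OC)cc3OC)cc(OC)c(OC)c2OC)c1 | intermediate
25 | CNP0319661.0 | Oc1cc(O)cc(Oc2c(Oc3c(O)cc(Oc4c(Oc5c(O)cc(Oc6c(Oc7c(O)cc(Oc8c(O)cc(O)cc8O)cc7O)cc(O)c(O)c6O)cc5O)cc(O)c(O)c4O)cc3O)cc(O)c(O)c2O)c1 | target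

**Step count**

Total steps: 17. Longest linear sequence: 17 steps (1 to 25; block 15 is made once in steps 1–9 and enters in steps 10, 12 and 14).

**Steps most likely to fail**

1. Step 4. The base may metalate a ring C–H next to a methoxy group instead of the vinylic position, or the alpha-lithio enol ether may lose aryloxide (carbenoid-type decomposition) before it meets the squarate, so that little 1,2-adduct forms. The fallback generates the same vinyllithium by tin–lithium exchange and sets out from phenol 3. KH and trichloroethylene in THF should give {4-[(E)-1,2-dichloroethenyl]oxy-3,5-dimethoxyphenoxy}tri(propan-2-yl)silane F1. n-BuLi (2.2 equiv, THF, −78 to −40 °C, then MeOH) should convert it by elimination and chlorine–lithium exchange into [4-(ethynyloxy)-3,5-dimethoxyphenoxy]tri(propan-2-yl)silane F2. Hydrostannation with Bu3SnH and Pd(PPh3)4 (zerovalent palladium) should place tin on the oxygen-bearing carbon and give tributyl(1-{2,6-dimethoxy-4-[(triisopropylsilyl)oxy]phenoxy}ethenyl)stannane F3. MeLi at −78 °C then gives vinyllithium 6 without any C–H deprotonation, and addition to 5 comes back to the route at 7.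

2. Step 14. C–O bond formation at the crowded phenoxide of the pentamer may be slow, so that protodebromination of 15 and oxidation of the electron-rich phenol compete at the temperature required. The fallback changes the coupling to an oxidative one with an aryl boron partner and sets out from bromide 15. Bromine–lithium exchange (n-BuLi, THF, −78 °C), B(OiPr)3 and mild aqueous work-up should give {3,5-dimethoxy-4-[3,4,5-trimethoxy-2-(methoxymethoxy)phenoxy]phenyl}boronic acid F4. F4 is coupled with phenol 20 under Chan–Lam conditions (Cu(OAc)2, pyridine, 4 Å sieves, CH2Cl2, air, rt). This coupling with divalent copper runs at room temperature and accepts di-ortho-substituted phenols when the boron partner is unhindered; it comes back to the route at 21.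

3. Step 17. Cleavage of the twenty methyl ethers may stop short, and the free polyphenol may degrade oxidatively during work-up and purification. The fallback sets out from 24 and isolates the product as a derivative. The crude product of the BBr3 cleavage is acetylated at once (Ac2O, pyridine, DMAP) to the icosaacetate of the target F5, which should be stable to air and silica and separable from under-demethylated material. Acid-catalysed methanolysis (HCl from AcCl in degassed MeOH, rt, Ar) then releases the polyphenol and comes back to the route at 25.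

**Further compounds**

F1 | step 4 | {4-[(E)-1,2-dichloroethenyl]oxy-3,5-dimethoxyphenoxy}tri(propan-2-yl)silane | Cl/C=C(/Cl)Oc1c(OC)cc(O[Si](C(C)C)(C(C)C)C(C)C)cc1OC
F2 | step 4 | [4-(ethynyloxy)-3,5-dimethoxyphenoxy]tri(propan-2-yl)silane | C#COc1c(OC)cc(O[Si](C(C)C)(C(C)C)C(C)C)cc1OC
F3 | step 4 | tributyl(1-{2,6-dimethoxy-4-[(triisopropylsilyl)oxy]phenoxy}ethenyl)stannane | C=C(Oc1c(OC)cc(O[Si](C(C)C)(C(C)C)C(C)C)cc1OC)[Sn](CCCC)(CCCC)CCCC
F4 | step 14 | {3,5-dimethoxy-4-[3,4,5-trimethoxy-2-(methoxymethoxy)phenoxy]phenyl}boronic acid | COCOc1c(Oc2c(OC)cc(B(O)O)cc2OC)cc(OC)c(OC)c1OC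
F5 | step 17 | icosaacetate of the target | CC(=O)Oc1cc(OC(C)=O)cc(Oc2c(Oc3c(OC(C)=O)cc(Oc4c(Oc5c(OC(C)=O)cc(Oc6c(Oc7c(OC(C)=O)cc(Oc8c(OC(C)=O)cc(OC(C)=O)cc8OC(C)=O)cc7OC(C)=O)cc(OC(C)=O)c(OC(C)=O)c6OC(C)=O)cc5OC(C)=O)cc(OC(C)=O)c(OC(C)=O)c4OC(C)=O)cc3OC(C)=O)cc(OC(C)=O)c(OC(C)=O)c2OC(C)=O)c1
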